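**Retrosynthetic overview**
1. Target 33 ⇐ C10 alcohol 32 ⇐ macrocyclic allylboronic ester 31 ⇐ 15-membered cyclic boronate 30: the 14-membered carbocycle is closed at C10–C11 by a ring-contracting 1,2-metallate shift of the open chain 28 (C10 magnesium carbenoid, C11 alkenyl-Bpin).
2. 28 ⇐ sp3–sp2 Negishi coupling at C4–C5 of epoxy iodide 12 (C5–C10) with vinyl iodide 26 (C11–C14, C1–C4, C15).
3. 12 ⇐ but-3-yn-1-ol + oxirane: carboalumination/oxirane opening (E-C7=C8), Shi epoxidation (C7, C8), sparteine lithiation/sulfinylation (stored C10 carbenoid).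
4. 26 ⇐ hex-5-ynoic acid + but-2-yn-1-ol: Evans alkylation (C1), MeMgBr (C15), carboalumination/borylation (E-C11=C12); the Z-C3=C4 unit comes from trans-hydroalumination/iodination.
5. Ring order: oxirane first (step 4), 14-membered ring last (step 16).

Assumption: cembrane numbering is used for the macrocycle (C1 = ring CH bearing the C15 acetoxyisopropyl group; C3=C4 Z; C7–C8 epoxide; C10 OAc; C11=C12 E), and the triisopropylbenzoate, oxazolidinone and sulfinyl groups are auxiliaries that leave no atoms in the target.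

**Step 1**
Reactants: 1 but-3-yn-1-ol
Product: 2 but-3-yn-1-yl 2,4,6-triisopropylbenzoate
Conditions: 2,4,6-triisopropylbenzoyl chloride, Et3N, DMAP (cat.), CH2Cl2, 0 °C → rt
Reagents that add atoms: 2,4,6-triisopropylbenzoyl chloride, CC(C)c1cc(C(C)C)c(C(=O)Cl)c(C(C)C)c1
Why: DMAP-catalysed esterification of a primary alcohol; the hindered benzoate later serves as directing group for lithiation and as leaving group in the 1,2-shift.

**Step 2**
Reactants: 2 but-3-yn-1-yl 2,4,6-triisopropylbenzoate; 3 oxirane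
Product: 6 (3E)-6-hydroxy-3-methylhex-3-en-1-yl 2,4,6-triisopropylbenzoate, via alkenyldimethylalane 4 (not isolated), via lithium alkenylalanate 5 (not isolated)
Conditions: Me3Al, Cp2ZrCl2 (20 mol%), CH2Cl2, 0 °C → rt; volatiles removed; n-BuLi, hexane/THF, −78 °C; 3, −78 °C → rt
Reagents that add atoms: trimethylaluminium, C[Al](C)C
Why: Negishi zirconium-catalysed syn-carboalumination gives the (E)-alkenylalane regioselectively, and its n-BuLi ate complex opens oxirane with retention of alkene geometry while the hindered ester stays inert.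

**Step 3**
Reactants: 6 (3E)-6-hydroxy-3-methylhex-3-en-1-yl 2,4,6-triisopropylbenzoate
Product: 8 (3E)-6-chloro-3-methylhex-3-en-1-yl 2,4,6-triisopropylbenzoate, via mesylate 7 (not isolated)
Conditions: MsCl, Et3N, CH2Cl2, 0 °C; then LiCl, DMF, 45 °C
Reagents that add atoms: lithium chloride, [Li+].[Cl-]
Why: Sulfonylation followed by SN2 displacement gives a primary chloride, which tolerates the later s-BuLi step where a bromide or iodide would not.

**Step 4**
Reactants: 8 (3E)-6-chloro-3-methylhex-3-en-1-yl 2,4,6-triisopropylbenzoate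
Product: 9 2-[(2R,3R)-3-(2-chloroethyl)-2-methyloxiran-2-yl]ethyl 2,4,6-triisopropylbenzoate
Conditions: D-fructose-derived Shi ketone (30 mol%), KHSO5 (Oxone), K2CO3, Bu4NHSO4, Na2B4O7 buffer, MeCN/CH2(OMe)2, 0 °C
Reagents that add atoms: potassium peroxymonosulfate, [K+].[O-]S(=O)(=O)OO
Why: Shi asymmetric epoxidation of the only alkene, an (E)-trisubstituted olefin, through the spiro dioxirane transition state gives the (R,R)-epoxide (C7, C8) with the D-fructose-derived ketone.

**Step 5**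
Reactants: 9 2-[(2R,3R)-3-(2-chloroethyl)-2-methyloxiran-2-yl]ethyl 2,4,6-triisopropylbenzoate
Product: 11 (1S)-2-[(2R,3R)-3-(2-chloroethyl)-2-methyloxiran-2-yl]-1-[(S)-(4-methylphenyl)sulfinyl]ethyl 2,4,6-triisopropylbenzoate, via lithiated benzoate 10 (not isolated)
Conditions: s-BuLi, (−)-sparteine, Et2O, −78 °C, 5 h; then added to (1R,2S,5R)-menthyl (S)-p-toluenesulfinate, THF, −78 °C → rt
Reagents that add atoms: (1R,2S,5R)-menthyl (S)-p-toluenesulfinate, CC(C)[C@@H]1CC[C@@H](C)C[C@H]1O[S@](=O)c2ccc(C)cc2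
Why: Hoppe-type sparteine-mediated enantioselective α-deprotonation (pro-S hydrogen) gives configurationally stable 10, which the Andersen sulfinate traps with retention at carbon and inversion at sulfur, storing the C10 carbenoid stereocentre as a sulfoxide.

**Step 6**
Reactants: 11 (1S)-2-[(2R,3R)-3-(2-chloroethyl)-2-methyloxiran-2-yl]-1-[(S)-(4-methylphenyl)sulfinyl]ethyl 2,4,6-triisopropylbenzoate
Product: 12 (1S)-2-[(2R,3R)-3-(2-iodoethyl)-2-methyloxiran-2-yl]-1-[(S)-(4-methylphenyl)sulfinyl]ethyl 2,4,6-triisopropylbenzoate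
Conditions: NaI, NaHCO3 (cat.), acetone, 55 °C
Reagents that add atoms: sodium iodide, [Na+].[I-]
Why: Finkelstein halide exchange (SN2, driven by NaCl precipitation) under neutral conditions gives the iodide needed for zinc insertion without touching epoxide or sulfinyl benzoate.

**Step 7**
Reactants: 13 but-2-yn-1-ol
Product: 15 (2Z)-3-iodobut-2-en-1-ol, via cyclic vinylalanate 14 (not isolated)
Conditions: NaAlH2(OCH2CH2OMe)2, Et2O, 0 °C → rt; then I2, THF, −78 → 0 °C
Reagents that add atoms: iodine, II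
Why: Hydroxyl-directed trans-hydroalumination of the propargylic alcohol places aluminium on C3, and iodinolysis with retention gives only the (Z)-vinyl iodide.

**Step 8**
Reactants: 15 (2Z)-3-iodobut-2-en-1-ol
Product: 16 (2Z)-1-bromo-3-iodobut-2-ene
Conditions: PBr3, Et2O, 0 °C
Reagents that add atoms: phosphorus tribromide, BrP(Br)Br
Why: SN2 bromination of the primary allylic alcohol leaves the vinyl iodide and the alkene geometry untouched.

**Step 9**
Reactants: 17 hex-5-ynoic acid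
Product: 19 (4S)-4-benzyl-3-(hex-5-ynoyl)-1,3-oxazolidin-2-one, via mixed pivalic anhydride 18 (not isolated)
Conditions: t-BuCOCl, Et3N, THF, −20 °C; then (S)-4-benzyloxazolidin-2-one, LiCl, −20 °C → rt
Reagents that add atoms: (S)-4-benzyloxazolidin-2-one, O=C1N[C@@H](Cc2ccccc2)CO1
Why: Mixed-anhydride N-acylation of the oxazolidinone attaches the Evans auxiliary in one flask.

**Step 10**
Reactants: 19 (4S)-4-benzyl-3-(hex-5-ynoyl)-1,3-oxazolidin-2-one; 16 (2Z)-1-bromo-3-iodobut-2-ene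
Product: 21 (4S)-4-benzyl-3-[(2R,4Z)-2-(but-3-yn-1-yl)-5-iodohex-4-enoyl]-1,3-oxazolidin-2-one, via sodium enolate 20 (not isolated)
Conditions: NaN(SiMe3)2 (1.05 equiv), THF, −78 °C; then 16, −78 → −40 °C
Reagents that add atoms: none
Why: Evans asymmetric alkylation, in which the chelated (Z)-enolate is attacked by the allylic bromide on the face opposite the benzyl group and sets C1 as (R); the imide α-hydrogen is far more acidic than the alkyne C–H.

**Step 11**
Reactants: 21 (4S)-4-benzyl-3-[(2R,4Z)-2-(but-3-yn-1-yl)-5-iodohex-4-enoyl]-1,3-oxazolidin-2-one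
Product: 22 methyl (2R,4Z)-2-(but-3-yn-1-yl)-5-iodohex-4-enoate
Conditions: NaOMe (30 mol%), MeOH/THF, 0 °C
Reagents that add atoms: methanol, CO
Why: Methoxide-catalysed transesterification cleaves the exocyclic acyl group and releases the auxiliary without epimerising the α-stereocentre at 0 °C.

**Step 12**
Reactants: 22 methyl (2R,4Z)-2-(but-3-yn-1-yl)-5-iodohex-4-enoate
Product: 23 (3R,5Z)-3-(but-3-yn-1-yl)-6-iodo-2-methylhept-5-en-2-ol
Conditions: MeMgBr (4 equiv), THF, −20 → 0 °C; H2O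
Reagents that add atoms: methylmagnesium bromide, C[Mg]Br
Why: Double Grignard addition to the ester builds the C15 dimethylcarbinol; the vinyl iodide is inert to MeMgBr, and any alkynylmagnesium formed from the terminal alkyne by the excess reagent is reprotonated on aqueous work-up.

**Step 13**
Reactants: 23 (3R,5Z)-3-(but-3-yn-1-yl)-6-iodo-2-methylhept-5-en-2-ol
Product: 25 (3R,5Z)-6-iodo-2-methyl-3-[(3E)-3-methyl-4-(4,4,5,5-tetramethyl-1,3,2-dioxaborolan-2-yl)but-3-en-1-yl]hept-5-en-2-ol, via alkenylalane alkoxide 24 (not isolated)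
Conditions: Me3Al (4 equiv), Cp2ZrCl2 (30 mol%), CH2Cl2, 0 °C → rt; volatiles removed; MeOBpin, THF, 0 °C → rt
Reagents that add atoms: trimethylaluminium, C[Al](C)C; 2-methoxy-4,4,5,5-tetramethyl-1,3,2-dioxaborolane, COB1OC(C)(C)C(C)(C)O1
Why: Negishi syn-carboalumination of the terminal alkyne (vinyl iodide inert, alcohol masked in situ as its aluminium alkoxide) followed by aluminium-to-boron transmetalation gives the (E)-2-methylalkenyl boronic ester with retention.

**Step 14**
Reactants: 25 (3R,5Z)-6-iodo-2-methyl-3-[(3E)-3-methyl-4-(4,4,5,5-tetramethyl-1,3,2-dioxaborolan-2-yl)but-3-en-1-yl]hept-5-en-2-ol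
Product: 26 (3R,5Z)-6-iodo-2-methyl-3-[(3E)-3-methyl-4-(4,4,5,5-tetramethyl-1,3,2-dioxaborolan-2-yl)but-3-en-1-yl]hept-5-en-2-yl acetate
Conditions: Ac2O, Et3N, DMAP (0.5 equiv), CH2Cl2, rt → 40 °C
Reagents that add atoms: acetic anhydride, CC(=O)OC(C)=O
Why: DMAP-catalysed (Steglich-type) acetylation of the tertiary alcohol installs the C15 acetate early, so that no free hydroxyl meets the organozinc and Grignard reagents of steps 15 and 16.

**Step 15**
Reactants: 12 (1S)-2-[(2R,3R)-3-(2-iodoethyl)-2-methyloxiran-2-yl]-1-[(S)-(4-methylphenyl)sulfinyl]ethyl 2,4,6-triisopropylbenzoate; 26 (3R,5Z)-6-iodo-2-methyl-3-[(3E)-3-methyl-4-(4,4,5,5-tetramethyl-1,3,2-dioxaborolan-2-yl)but-3-en-1-yl]hept-5-en-2-yl acetate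
Product: 28 (1S)-2-{(2R,3R)-3-[(3Z,6R,9E)-6-(2-acetoxypropan-2-yl)-3,9-dimethyl-10-(4,4,5,5-tetramethyl-1,3,2-dioxaborolan-2-yl)deca-3,9-dien-1-yl]-2-methyloxiran-2-yl}-1-[(S)-(4-methylphenyl)sulfinyl]ethyl 2,4,6-triisopropylbenzoate, via alkylzinc iodide 27 (not isolated)
Conditions: Zn dust, LiCl, THF, 30 °C; then 26, PdCl2[P(t-Bu)2(C6H4-4-NMe2)]2 (3 mol%), N-methylimidazole, THF, rt
Reagents that add atoms: none
Why: Negishi sp3–sp2 cross-coupling, in which zinc inserts only into the primary C–I bond and palladium couples at the vinyl iodide with retention of (Z) geometry, while base-free conditions leave Bpin, epoxide, acetate and sulfinyl benzoate untouched.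

**Step 16**
Reactants: 28 (1S)-2-{(2R,3R)-3-[(3Z,6R,9E)-6-(2-acetoxypropan-2-yl)-3,9-dimethyl-10-(4,4,5,5-tetramethyl-1,3,2-dioxaborolan-2-yl)deca-3,9-dien-1-yl]-2-methyloxiran-2-yl}-1-[(S)-(4-methylphenyl)sulfinyl]ethyl 2,4,6-triisopropylbenzoate
Product: 32 (1R,3Z,7R,8R,10R,11E)-7,8-epoxy-10-hydroxycembra-3,11-dien-15-yl acetate, via magnesium carbenoid 29 (not isolated), via cyclic boronate complex 30 (not isolated), via macrocyclic allylboronic ester 31 (not isolated)
Conditions: i-PrMgCl·LiCl (1.3 equiv, syringe pump), THF (0.001 M), −78 °C; then −78 °C → rt, 12 h; then H2O2, aq. NaOH, 0 °C, 30 min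
Reagents that add atoms: hydrogen peroxide, OO
Why: Proposed new method: sulfoxide–magnesium exchange unmasks the configurationally stable α-magnesiated benzoate 29, which at high dilution is captured by the alkenyl-Bpin at the other chain end to give the 15-membered cyclic boronate 30; the alkenyl carbon then migrates from boron to C10 anti to the departing triisopropylbenzoate, contracting the boron-containing 15-ring to the 14-membered carbocycle 31 and setting C10 with inversion, and oxidation with retention gives the (10R)-alcohol; the closest known reaction is the intermolecular lithiation–borylation (Matteson/Hoppe–Aggarwal homologation) of boronic esters with magnesium carbenoids made in situ from α-sulfinyl benzoates, which has not been used to close or contract a macrocycle.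

**Step 17**
Reactants: 32 (1R,3Z,7R,8R,10R,11E)-7,8-epoxy-10-hydroxycembra-3,11-dien-15-yl acetate
Product: 33 (1R,3Z,7R,8R,10R,11E)-7,8-epoxycembra-3,11-diene-10,15-diyl diacetate (CNP0282098.2)
Conditions: Ac2O, pyridine, DMAP (cat.), CH2Cl2, 0 °C → rt
Reagents that add atoms: acetic anhydride, CC(=O)OC(C)=O
Why: Nucleophile-catalysed acetylation of the secondary allylic alcohol under mild basic conditions that spare the epoxide.

**Compound list**
1 | but-3-yn-1-ol | C#CCCO | starting material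
2 | but-3-yn-1-yl 2,4,6-triisopropylbenzoate | C#CCCOC(=O)c1c(C(C)C)cc(C(C)C)cc1C(C)C | intermediate
3 | oxirane | C1CO1 | starting material
4 | (E)-alkenyldimethylalane from 2 (AlMe2 on the former terminal alkyne carbon, cis to the new methyl) | C[Al](C)/C=C(\C)CCOC(=O)c1c(C(C)C)cc(C(C)C)cc1C(C)C | intermediate
5 | lithium butyl(dimethyl)alkenylalanate of 4 | [Li+].CCCC[Al-](C)(C)/C=C(\C)CCOC(=O)c1c(C(C)C)cc(C(C)C)cc1C(C)C | intermediate
6 | (3E)-6-hydroxy-3-methylhex-3-en-1-yl 2,4,6-triisopropylbenzoate | OCC/C=C(\C)CCOC(=O)c1c(C(C)C)cc(C(C)C)cc1C(C)C | intermediate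
7 | (3E)-3-methyl-6-(methylsulfonyloxy)hex-3-en-1-yl 2,4,6-triisopropylbenzoate | CS(=O)(=O)OCC/C=C(\C)CCOC(=O)c1c(C(C)C)cc(C(C)C)cc1C(C)C | intermediate
8 | (3E)-6-chloro-3-methylhex-3-en-1-yl 2,4,6-triisopropylbenzoate | ClCC/C=C(\C)CCOC(=O)c1c(C(C)C)cc(C(C)C)cc1C(C)C | intermediate
9 | 2-[(2R,3R)-3-(2-chloroethyl)-2-methyloxiran-2-yl]ethyl 2,4,6-triisopropylbenzoate | ClCC[C@H]1O[C@]1(C)CCOC(=O)c2c(C(C)C)cc(C(C)C)cc2C(C)C | intermediate
10 | (1S)-1-lithio derivative of 9 (lithium on the O-bearing carbon, sparteine complex) | ClCC[C@H]1O[C@]1(C)C[C@@H](OC(=O)c2c(C(C)C)cc(C(C)C)cc2C(C)C)[Li] | intermediate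
11 | (1S)-2-[(2R,3R)-3-(2-chloroethyl)-2-methyloxiran-2-yl]-1-[(S)-(4-methylphenyl)sulfinyl]ethyl 2,4,6-triisopropylbenzoate | ClCC[C@H]1O[C@]1(C)C[C@@H](OC(=O)c2c(C(C)C)cc(C(C)C)cc2C(C)C)[S@@](=O)c3ccc(C)cc3 | intermediate
12 | (1S)-2-[(2R,3R)-3-(2-iodoethyl)-2-methyloxiran-2-yl]-1-[(S)-(4-methylphenyl)sulfinyl]ethyl 2,4,6-triisopropylbenzoate | ICC[C@H]1O[C@]1(C)C[C@@H](OC(=O)c2c(C(C)C)cc(C(C)C)cc2C(C)C)[S@@](=O)c3ccc(C)cc3 | intermediate
13 | but-2-yn-1-ol | CC#CCO | starting material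
14 | sodium cyclic vinylalanate (five-membered O–Al–C ring, two 2-methoxyethoxy ligands on Al) | [Na+].CC1=CCO[Al-]1(OCCOC)OCCOC | intermediate
15 | (2Z)-3-iodobut-2-en-1-ol | OC/C=C(/C)I | intermediate
16 | (2Z)-1-bromo-3-iodobut-2-ene | BrC/C=C(/C)I | intermediate
17 | hex-5-ynoic acid | C#CCCCC(=O)O | starting material
18 | hex-5-ynoic pivalic anhydride | C#CCCCC(=O)OC(=O)C(C)(C)C | intermediate
19 | (4S)-4-benzyl-3-(hex-5-ynoyl)-1,3-oxazolidin-2-one | C#CCCCC(=O)N1[C@@H](Cc2ccccc2)COC1=O | intermediate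
20 | sodium (Z)-enolate of 19 | [Na+].C#CCC/C=C(\[O-])N1[C@@H](Cc2ccccc2)COC1=O | intermediate
21 | (4S)-4-benzyl-3-[(2R,4Z)-2-(but-3-yn-1-yl)-5-iodohex-4-enoyl]-1,3-oxazolidin-2-one | C#CCC[C@H](C/C=C(/C)I)C(=O)N1[C@@H](Cc2ccccc2)COC1=O | intermediate
22 | methyl (2R,4Z)-2-(but-3-yn-1-yl)-5-iodohex-4-enoate | C#CCC[C@H](C/C=C(/C)I)C(=O)OC | intermediate
23 | (3R,5Z)-3-(but-3-yn-1-yl)-6-iodo-2-methylhept-5-en-2-ol | C#CCC[C@H](C/C=C(/C)I)C(C)(C)O | intermediate
24 | (E)-alkenyldimethylalane of 23 with the alcohol as its dimethylaluminium alkoxide | C[Al](C)/C=C(\C)CC[C@H](C/C=C(/C)I)C(C)(C)O[Al](C)C | intermediate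
25 | (3R,5Z)-6-iodo-2-methyl-3-[(3E)-3-methyl-4-(4,4,5,5-tetramethyl-1,3,2-dioxaborolan-2-yl)but-3-en-1-yl]hept-5-en-2-ol | CC1(C)OB(/C=C(\C)CC[C@H](C/C=C(/C)I)C(C)(C)O)OC1(C)C | intermediate
26 | (3R,5Z)-6-iodo-2-methyl-3-[(3E)-3-methyl-4-(4,4,5,5-tetramethyl-1,3,2-dioxaborolan-2-yl)but-3-en-1-yl]hept-5-en-2-yl acetate | CC1(C)OB(/C=C(\C)CC[C@H](C/C=C(/C)I)C(C)(C)OC(C)=O)OC1(C)C | intermediate
27 | alkylzinc iodide of 12 (ZnI in place of I) | I[Zn]CC[C@H]1O[C@]1(C)C[C@@H](OC(=O)c2c(C(C)C)cc(C(C)C)cc2C(C)C)[S@@](=O)c3ccc(C)cc3 | intermediate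
28 | (1S)-2-{(2R,3R)-3-[(3Z,6R,9E)-6-(2-acetoxypropan-2-yl)-3,9-dimethyl-10-(4,4,5,5-tetramethyl-1,3,2-dioxaborolan-2-yl)deca-3,9-dien-1-yl]-2-methyloxiran-2-yl}-1-[(S)-(4-methylphenyl)sulfinyl]ethyl 2,4,6-triisopropylbenzoate | CC1(C)OB(/C=C(\C)CC[C@H](C/C=C(/C)CC[C@H]2O[C@]2(C)C[C@@H](OC(=O)c3c(C(C)C)cc(C(C)C)cc3C(C)C)[S@@](=O)c4ccc(C)cc4)C(C)(C)OC(C)=O)OC1(C)C | intermediate
29 | magnesium carbenoid of 28 (MgCl in place of the sulfinyl group, same configuration) | CC1(C)OB(/C=C(\C)CC[C@H](C/C=C(/C)CC[C@H]2O[C@]2(C)C[C@@H](OC(=O)c3c(C(C)C)cc(C(C)C)cc3C(C)C)[Mg]Cl)C(C)(C)OC(C)=O)OC1(C)C | intermediate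
30 | 15-membered cyclic boronate complex (boron bonded to C10 and C11, benzoate still on C10, MgCl counter-ion) | CC1(C)O[B-]2(OC1(C)C)/C=C(\C)CC[C@@H](C(C)(C)OC(C)=O)C/C=C(/C)CC[C@H]3O[C@]3(C)C[C@H]2OC(=O)c4c(C(C)C)cc(C(C)C)cc4C(C)C.[Mg+]Cl | intermediate
31 | (1R,3Z,7R,8R,10R,11E)-7,8-epoxy-10-(4,4,5,5-tetramethyl-1,3,2-dioxaborolan-2-yl)cembra-3,11-dien-15-yl acetate | CC1(C)OB(OC1(C)C)[C@H]2/C=C(\C)CC[C@@H](C(C)(C)OC(C)=O)C/C=C(/C)CC[C@H]3O[C@]3(C)C2 | intermediate
32 | (1R,3Z,7R,8R,10R,11E)-7,8-epoxy-10-hydroxycembra-3,11-dien-15-yl acetate | O[C@H]1/C=C(\C)CC[C@@H](C(C)(C)OC(C)=O)C/C=C(/C)CC[C@H]2O[C@]2(C)C1 | intermediate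
33 | (1R,3Z,7R,8R,10R,11E)-7,8-epoxycembra-3,11-diene-10,15-diyl diacetate (CNP0282098.2) | CC(=O)O[C@H]1/C=C(\C)CC[C@@H](C(C)(C)OC(C)=O)C/C=C(/C)CC[C@H]2O[C@]2(C)C1 | target

**Totals**
Total step count: 17.
Longest linear sequence: 10 steps (steps 7, 8 and 10–17, from but-2-yn-1-ol 13 to 33). The branches from hex-5-ynoic acid 17 (steps 9–17) and from but-3-yn-1-ol 1 (steps 1–6 then 15–17) are 9 steps each.

**Steps most likely to fail**

Step 16 (the new ring-contracting macrocyclisation). Risks are oligomerisation, slow capture of the magnesium carbenoid by the remote boronic ester, and attack of the Grignard reagent on boron. The fallback uses known chemistry, sets out from 9 (together with 26) and returns to the route at 33. Epoxy chloride 9 is lithiated with s-BuLi (no excess)/(−)-sparteine to 10, and boronic ester 26 is added as the electrophile. This ordinary intermolecular lithiation–borylation gives, after the 1,2-shift on warming, the open-chain allylboronic ester F1, and H2O2/NaOH in the same flask gives the (R)-allylic alcohol F2. Acetylation (Ac2O, pyridine, DMAP) gives the diacetate chloride F3, and NaI in acetone gives the diacetate iodide F4. Zinc insertion (Zn, LiCl) gives the alkylzinc iodide F5. An intramolecular Negishi coupling at high dilution with a zerovalent palladium catalyst generated from PdCl2[P(t-Bu)2(C6H4-4-NMe2)]2 then closes the 14-membered ring at C4–C5 and gives 33 directly; oxidative addition at the vinyl iodide is expected to outpace ionisation of the hindered secondary allylic acetate.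

Step 5 (five hours of s-BuLi/sparteine in the presence of the trisubstituted epoxide and the alkyl chloride). The fallback sets out from 8 and returns at 11. The alkene chloride 8, which has no epoxide yet, is deprotonated with s-BuLi/(−)-sparteine to the lithiated alkenyl benzoate F6 and quenched with Me3SnCl to the (S)-α-stannyl benzoate F7. Shi epoxidation under the conditions of step 4 gives the stannyl epoxide F8. Tin–lithium exchange with n-BuLi (−78 °C, minutes, retention) then regenerates 10 with only brief exposure of the epoxide to an organolithium, and 10 is sulfinylated as in step 5 to give 11.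

Step 15 (Lewis-acidic zinc salts next to a trisubstituted epoxide; a sulfoxide on the zinc reagent; retention of the Z-vinyl geometry). The fallback sets out from 12 and 26 and returns at 28. It avoids any organozinc by a silyl-radical-mediated nickel/photoredox cross-electrophile coupling of the two iodides (NiCl2(dme), 4,4′-di-tert-butyl-2,2′-bipyridine, [Ir(dF(CF3)ppy)2(dtbbpy)]PF6, (Me3Si)3SiH, Na2CO3, 1,2-dimethoxyethane, blue light, rt), which gives 28 directly and makes no new compound.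

**Further compounds**
F1 | step 16 | open-chain (10R)-allylboronic ester: 26 joined at C11 to C10 of the epoxy chloride chain, Bpin on C10 | ClCC[C@H]1O[C@]1(C)C[C@@H](B2OC(C)(C)C(C)(C)O2)/C=C(\C)CC[C@H](C/C=C(/C)I)C(C)(C)OC(C)=O
F2 | step 16 | open-chain (10R)-allylic alcohol (C5 chloride, C4 vinyl iodide, C15 acetate) | ClCC[C@H]1O[C@]1(C)C[C@@H](O)/C=C(\C)CC[C@H](C/C=C(/C)I)C(C)(C)OC(C)=O
F3 | step 16 | open-chain C10,C15-diacetate chloride | ClCC[C@H]1O[C@]1(C)C[C@@H](OC(C)=O)/C=C(\C)CC[C@H](C/C=C(/C)I)C(C)(C)OC(C)=O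
F4 | step 16 | open-chain C10,C15-diacetate iodide | ICC[C@H]1O[C@]1(C)C[C@@H](OC(C)=O)/C=C(\C)CC[C@H](C/C=C(/C)I)C(C)(C)OC(C)=O
F5 | step 16 | alkylzinc iodide of F4 | I[Zn]CC[C@H]1O[C@]1(C)C[C@@H](OC(C)=O)/C=C(\C)CC[C@H](C/C=C(/C)I)C(C)(C)OC(C)=O
F6 | step 5 | (1S)-1-lithio derivative of 8 | ClCC/C=C(\C)C[C@@H](OC(=O)c1c(C(C)C)cc(C(C)C)cc1C(C)C)[Li]
F7 | step 5 | (1S,3E)-6-chloro-3-methyl-1-(trimethylstannyl)hex-3-en-1-yl 2,4,6-triisopropylbenzoate | ClCC/C=C(\C)C[C@@H](OC(=O)c1c(C(C)C)cc(C(C)C)cc1C(C)C)[Sn](C)(C)C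
F8 | step 5 | (1S)-2-[(2R,3R)-3-(2-chloroethyl)-2-methyloxiran-2-yl]-1-(trimethylstannyl)ethyl 2,4,6-triisopropylbenzoate | ClCC[C@H]1O[C@]1(C)C[C@@H](OC(=O)c2c(C(C)C)cc(C(C)C)cc2C(C)C)[Sn](C)(C)C
F0 | step 15 | none | none
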